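A flat plateau tempts one to read the ring's yield as a constant of the chemistry, but flatness shows that a flask has stopped, not where it stopped.

| flask | starting material | protic impurity | remark | time |
|---|---|---|---|---|
| Friday's | 1.5 M | 0.88 M | run made earlier |  |
| Saturday's | 1.5 M | 1.9 M | run made earlier |  |
| Wednesday's | 1.6 M | 0.75 M | run made earlier |  |
| delta | 1.0 M | 1.50 M |  | 5.0 h |
| gamma | 1.5 M | 0.750 M |  | 8.0 h |

- Friday's (time / h: ring / %, starting material / %): 0.417: 66.5, 0.9; 0.667: 68.4, 0.1; 1.00: 69.7, 0.4; 1.50: 69.4, 0.3; 2.50: 69.5, 0; 4.00: 70.1, 0.2; 6.00: 70.0, 0.5
- Saturday's (time / h: ring / %, starting material / %): 0.333: 65.4, 0.5; 0.833: 68.6, 0; 1.50: 68.9, 0; 2.50: 69.6, 0.3; 3.00: 69.6, 0.3; 4.00: 69.5, 0; 6.00: 68.9, 0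
- Wednesday's (time / h: ring / %, starting material / %): 0.500: 66.7, 0; 1.33: 68.6, 0; 2.50: 68.9, 0; 4.00: 68.1, 0; 6.00: 68.6, 0.4

(each reading ± 0.3 percentage points)



* the winner by amount of ring, in percent of the starting material charged; "neither" if no more than 2 percentage points parts them (delta / gamma / neither)
* how much ring is there at the end, in percent of the starting material charged: delta
* how much ring is there at the end, in percent of the starting material charged: gamma

In Friday's run the ring is on its plateau by 1.00 h, and starting material reads 0.5% at 6.00 h. Averaged, the plateaus read 69.7% on Friday, 69.3% on Saturday and 68.5% on Wednesday.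

Suppose a rival of ring closure grows with the concentration c of starting material, so that the ring's share of turnover is one over one plus gc. Here g is the selectivity factor per molar. As c falls from the charge to nil, replace the curve by its mean, half the charge. Friday's plateau then gives g = 0.579 M⁻¹, and this g gives Wednesday 68.4%, against the 68.5% read.

For delta the mean form gives 77.6%, and for gamma, with the starting material of Friday's run, 69.7%. The exact average over the curve, the logarithm of one plus gc divided by gc, stands 2.3 percentage points above the mean form at Friday's charge and 1.3 points above it at delta's. Taking that difference off leaves a gap of 6.9 points.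

For "neither", delta's extra impurity would have to bring that gap down to 2 points. That needs about 15.2 times the cost per molar read, with its scatter, from Friday's run to Saturday's. This reckoning puts delta near 76.4% and gamma at 69.7%.

The forecast says delta, with 76% for delta and 69.5% for gamma, slightly below this reckoning on both, and adds: “This extrapolation rests on a narrow concentration range, so delta's uncertainty is wide.”

The flask gives delta: delta ends at 76.6% and gamma at 69.8%.

    starting material + ring → side product (k = 1.20 × 10⁻⁴ M⁻¹ s⁻¹)
    starting material → ring (k = 0.00630 s⁻¹)
    2 starting material → open dimer (k = 0.00220 M⁻¹ s⁻¹)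
    starting material + protic impurity → quenched substrate (k = 5.10 × 10⁻⁵ M⁻¹ s⁻¹)
    starting material ⇌ dormant form (K = 0.930, k = 0.00130 s⁻¹)

The main reason for gamma's shortfall is the path from two starting material to open dimer: struck out, it lets gamma's ring rise from 69.8% to 96.7%. That path is second order in starting material, the form supposed for the rival behind g. For the neighbour flask, gamma with its starting material cut to 0.90 M, the mean form with the same g gives 79.3%, and that flask ends at 78.6%.

The numbers in the tables come from a simulation with constants of no real substance, noise included.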